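## The problem

Compound 18, (3S)-7-hydroxy-3-[2-hydroxy-4-methoxy-5-(3-methylbut-2-enyl)phenyl]chroman-4-one, is an isoflavanone. Ring A (a 7-hydroxylated benzene) is fused to the pyranone ring C (O1, C2, C3, C4), and ring B hangs from C3 as a 1,2,4,5-tetrasubstituted benzene with 2'-OH, 4'-OMe and a 5'-prenyl group. The only stereocentre is C3; it is benzylic and alpha to the C4 ketone, so it epimerises through the enol, and nothing else in the molecule can direct it. It therefore has to be set by a reagent, late, and kept away from base afterwards. The prenyl alkene excludes hydrogenolysis, strong acid and any carbene or electrophile still present when it is introduced; the phenols must be masked during oxidation; and a free 2'-OH beside a C4 carbinol closes to a pterocarpan under acid. Ring B has the pattern of 2-hydroxy-4-methoxybenzaldehyde substituted at C5, the position that electrophiles attack. The feature that opens a short route is that C3, with ring B attached, lies between C2 and C4, and that these two atoms are already bonded to each other in the five-membered ring of 6-hydroxybenzofuran-3(2H)-one, which also contains O1 and all of ring A. Ring C can therefore arise by inserting one carbon atom, carrying ring B, into that bond.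

## Retrosynthesis

Abbreviations: TBS = tert-butyldimethylsilyl, TIPS = triisopropylsilyl.

**Unmasking the phenols (18 from 17).** The last cut is at the two O–Si bonds. Silyl ethers are preferred to benzyl or acetal groups because their removal needs neither hydrogen nor strong acid, both of which endanger the prenyl group. Fluoride buffered with acetic acid should not be basic enough to enolise C3. Precursor 17 differs from 18 only by a TBS group on O7 and a TIPS group on O2'. The forward step must cleave both without removing the C3 hydrogen.

**Setting C3 (17 from 14 by way of 16).** Removing the hydrogens at C2 and C3 leads back to the flat isoflavone 14. In the forward direction a chiral ruthenium hydride first saturates C2=C3 to the racemic ketone 15. C3 of 15 epimerises freely, and the catalyst reduces one enantiomer to the cis carbinol 16; reoxidation at C4 gives 17. This redox detour is preferred to an auxiliary or an early stereocentre. The centre is created by a catalyst after all carbon–carbon bonds are in place, and afterwards it meets only a buffered oxidation and a buffered desilylation. The reduction must be selective for the cis diastereomer and for one face. The silyl group on O2' must stay on so that the carbinol cannot close onto ring B.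

**Attaching the prenyl group (14 from 12 and 13).** The C5'–CH2 bond is cut to aryl bromide 12 and stannane 13. The prenyl group is introduced after the ring expansion because a trisubstituted alkene would compete for the carbene of the key step. Bromine is inert to that carbene and marks C5' from the first step of the ring B sequence. The coupling must deliver the prenyl group through its CH2 terminus; it needs neither base nor fluoride, which suits the silyl ethers.

**Ring C by one-carbon insertion (12 from 2 and 10).** Cutting C2–C3 and C3–C4 excises C3 from the isoflavone. What remains is a benzofuran in which C2 and C4 are bonded, the silyl enol ether 2; C3 becomes the carbene carbon of an arylchlorocarbene stored as diazirine 10. The usual isoflavone cuts are C3–C1' (coupling of a 3-halochromone) or C2 (formylation of a deoxybenzoin). Against these, the present cut forms both ring C bonds to C3 in one operation, uses a ring A component one step from a commercial compound, and avoids acylation of an electron-rich phenol. The forward reaction passes through chlorocyclopropane 11, which must open across the ring-fusion bond with loss of chloride and of the enol silyl group. It requires clean carbene transfer to the enol double bond, so nothing else in 2 or 10 may intercept the carbene.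

**Ring A component (2 from 1).** Both O–Si bonds of 2 are cut to commercial 1. One silylating agent serves the phenol and the ketone enol.

**Carbene precursor (10 from 3).** The diazirine is traced to amidinium salt 9 (N–N and C–Cl bonds), 9 to nitrile 7 (C–N bond), 7 to aldehyde 5 through oxime 6, 5 to phenol 4 (O–Si bond) and 4 to commercial 3 (C–Br bond). The silyl group on this oxygen must pass a lithium amide, hydrogen chloride and alkaline hypochlorite, hence TIPS and not TBS. A silyl group is kept because, unlike a methoxymethyl or benzyl group, it offers the neighbouring carbene no C–H bond alpha to oxygen. Bromination comes first because in 3 the hydroxy and methoxy groups together direct to C5.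

## Roads not taken

**Alternative 1: photogenerated quinoketene hetero-Diels–Alder.**
- Cut: C3–C4 and O1–C2.
- Forward key step: irradiation of benzodioxinone A1 releases the ortho-quinoketene A3, which adds as a heterodiene to aryl enol ether A2 and gives the 2-methoxyisoflavanone A4 as a diastereomer mixture. Loss of the C2 methoxy group then gives isoflavone A5.
- Merits: it is convergent and the regiochemistry is inherent, since the nucleophilic enol ether carbon meets the ketene carbon. The prenyl group is present from the start, so no late tin coupling is needed. Ketene–enol ether cycloadditions of this kind are closer to established practice than a carbene insertion into a benzofuran.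
- Weak points: both stereocentres of A4 are erased, so the stereochemical problem is untouched and the route meets the chosen one at an isoflavone. A2 must be made by olefination with the prenyl group already in place. The styrene-type enol ether A2 absorbs near A1 and can isomerise or add (2+2) to the ketene C=C bond. The methoxymethyl ethers require acid at the end, next to a prenyl group and an epimerisable C3.
- Comparison: in precedent for the key step this road is ahead. The chosen plan sets against it a ring A component made in one step, no enol ether synthesis, thermal conditions, direct formation of the isoflavone, and a non-acidic final deprotection.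

**Alternative 2: ring A by Diels–Alder benzannulation of an ynone.**
- Cut: C4a–C8a and C5–C6, that is, ring A itself.
- Forward key step: the bis(silyloxy)diene A7 adds across the terminal alkyne of ynone A6 and the adduct aromatises to the dihydroxyphenyl ketone A8. Oxa-Michael addition and β-elimination would then close ring C to isoflavone A9.
- Merits: the cycloaddition–aromatisation is an established reaction type. The diene fixes the oxygenation pattern, and the ring A hydroxy groups appear without protection.
- Weak points: the key step is spent on a 1,3-dioxygenated benzene ring, the most readily available part of the molecule. A6 has two electrophilic sites (the alkynone and the β-methoxy enone) and would itself need a multistep synthesis with prenyl and acetal groups already present. Ring C still has to be closed and C3 still has to be set, again through an isoflavone.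
- Comparison: the route is clearly longer and solves no problem the chosen plan leaves open. Its one advantage is a precedented key step. The chosen plan answers that with brevity and with a fallback built on the known dihalocarbene ring expansion of silyl enol ethers.

**Alternative 3: acylium closure of a pre-set chiral aryloxy acid.**
- Cut: C4–C4a.
- Forward key step: the (S)-acid A10, activated as a mixed anhydride, acylates its silyloxyphenoxy ring ortho to the ether oxygen and para to the silyloxy group. This gives A11, the bis-TIPS analogue of 17, and desilylation gives 18.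
- Merits: the stereocentre is made once, before ring closure, and there is no reduction–oxidation detour at C4. The closure is classical and only one step follows it. In these respects this road is better than the chosen plan.
- Weak points: an activated α-aryl acyl species loses configuration easily, through a ketene or through enolisation. The strong acid set free on activation threatens the prenyl alkene and the silyl ethers. A10 needs its own enantioselective synthesis, and as an α-aryl-β-aryloxy acid it can lose the aryloxy group by elimination under base.
- Comparison: the chosen plan creates C3 by a catalyst-controlled reduction with dynamic kinetic resolution and then exposes it to two buffered steps only. In alternative 3 the same centre must survive acylium chemistry. The final desilylation and its risk are common to both.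

Key step: step 7

Remark on the chemistry: the (S,S)-configured ruthenium catalyst is assumed to deliver hydride to C4 in the sense known for 4-chromanone, giving the (4S) carbinol; the cis relationship then makes C3 (S). If the sense proved opposite, the (R,R) catalyst would be used.

## Route

Step 1
Reactants: 1 6-hydroxybenzofuran-3(2H)-one
Product: 2 3,6-bis(tert-butyldimethylsilyloxy)benzofuran
Conditions: TBSOTf (2.3 equiv), Et3N, CH2Cl2, 0 °C to rt
Reagents that add atoms: tert-butyldimethylsilyl trifluoromethanesulfonate, CC(C)(C)[Si](C)(C)OS(=O)(=O)C(F)(F)F
Why: O-silylation of the phenol and soft enolisation with O-silylation of the ketone (silyl triflate and amine); enolisation is driven by formation of the aromatic furan, so the silyl enol ether should form completely and be isolable on base-washed silica.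

Step 2
Reactants: 3 2-hydroxy-4-methoxybenzaldehyde
Product: 4 5-bromo-2-hydroxy-4-methoxybenzaldehyde
Conditions: Br2, CH2Cl2, 0 °C
Reagents that add atoms: bromine, BrBr
Why: Electrophilic aromatic bromination; C5 is para to the hydroxy group, ortho to the methoxy group and meta to the aldehyde, whereas C3 is flanked by two substituents, so monobromination at C5 is expected.

Step 3
Reactants: 4 5-bromo-2-hydroxy-4-methoxybenzaldehyde
Product: 5 5-bromo-4-methoxy-2-(triisopropylsilyloxy)benzaldehyde
Conditions: TIPSCl, imidazole, DMF, rt
Reagents that add atoms: chlorotriisopropylsilane, CC(C)[Si](Cl)(C(C)C)C(C)C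
Why: Standard silylation of a phenol with an imidazole-activated silyl chloride; TIPS is chosen because this ether must later withstand a lithium amide, hydrogen chloride and alkaline hypochlorite.

Step 4
Reactants: 5 5-bromo-4-methoxy-2-(triisopropylsilyloxy)benzaldehyde
Product: 7 5-bromo-4-methoxy-2-(triisopropylsilyloxy)benzonitrile, via aldoxime 6 (not isolated)
Conditions: NH2OH·HCl, pyridine, rt; then (CF3CO)2O, 0 °C to rt
Reagents that add atoms: hydroxylamine hydrochloride, Cl.NO
Why: Condensation to the aldoxime and dehydration through its O-trifluoroacetate (base-induced elimination); the silyl group on the ortho oxygen prevents closure to a benzisoxazole.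

Step 5
Reactants: 7 5-bromo-4-methoxy-2-(triisopropylsilyloxy)benzonitrile
Product: 9 5-bromo-4-methoxy-2-(triisopropylsilyloxy)benzamidinium chloride, via lithium N,N'-bis(trimethylsilyl)amidinate 8 (not isolated)
Conditions: LiN(SiMe3)2, THF, 0 °C to rt; then HCl (4 M in dioxane), 0 °C
Reagents that add atoms: lithium bis(trimethylsilyl)amide, [Li+].C[Si](C)(C)[N-][Si](C)(C)C; hydrogen chloride, Cl
Why: Addition of the silylamide to the nitrile with 1,3-silyl shift, then cleavage of both N–Si bonds by anhydrous HCl (the standard nitrile-to-amidine sequence); the amide base does not exchange with the aryl bromide, and the bulky TIPS group should resist O-to-N migration and brief anhydrous acid.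

Step 6
Reactants: 9 5-bromo-4-methoxy-2-(triisopropylsilyloxy)benzamidinium chloride
Product: 10 3-[5-bromo-4-methoxy-2-(triisopropylsilyloxy)phenyl]-3-chloro-3H-diazirine
Conditions: NaOCl (aq), LiCl, DMSO, hexane, 0 °C to rt
Reagents that add atoms: sodium hypochlorite, [Na+].[O-]Cl; lithium chloride, [Li+].[Cl-]
Why: Graham oxidation: N,N'-dichlorination of the amidine, base-induced N–N closure and return of chloride to carbon give the 3-aryl-3-chlorodiazirine; the hexane layer removes the product from the alkaline phase, and 10 is kept cold and dark and used without storage.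

Step 7
Reactants: 2 3,6-bis(tert-butyldimethylsilyloxy)benzofuran; 10 3-[5-bromo-4-methoxy-2-(triisopropylsilyloxy)phenyl]-3-chloro-3H-diazirine
Product: 12 5'-bromo-7-(tert-butyldimethylsilyloxy)-4'-methoxy-2'-(triisopropylsilyloxy)isoflavone, via chlorocyclopropane adduct 11 (not isolated)
Conditions: 2 (2 equiv), Na2CO3, MeCN, 50 °C, dark, slow addition of 10
Reagents that add atoms: none
Why: Proposed new method: warming expels N2 from 10 and gives a singlet arylchlorocarbene, which adds in a concerted (2+1) fashion to the C2=C3 enol ether bond of 2, the most electron-rich π bond present because both O1 and the silyloxy group donate into it, to give 11. In 11 the chlorine-bearing carbon lies between two oxygen-substituted carbons, so loss of chloride with disrotatory 2π-electrocyclic opening breaks the former furan C2–C3 bond and gives a 4-silyloxybenzopyrylium chloride, which is desilylated at oxygen by its own chloride to 12 and TBSCl. The closest known reaction types are carbon-atom insertion into indoles and pyrroles by arylchlorodiazirines and the dihalocarbene ring expansion of cyclic silyl enol ethers to 2-haloenones; the enol ether substrate of the second is combined here with the aryl-bearing carbene of the first. Ring C is closed by one-atom expansion of the furan ring and not by cyclisation: both new bonds (C2–C3 and C3–C4 of the isoflavone) come from the cyclopropanation and the old ring bond is the one that breaks. No stereocentre remains, because the three centres of 11 are erased on opening. The step needs site selectivity for the enol double bond over the arenes, which its two oxygen donors should secure, and opening across the ring-fusion bond, which is the only mode that gives an aromatic pyrylium ion stabilised by both oxygens. It also needs ionisation of both chloro epimers of 11; the 2,4-dioxygenated aryl group stabilises the cyclopropyl cation, so the endo/exo restriction of a strictly concerted opening should be relaxed. Carbene side reactions are limited by design: 10 has no alkene and no reachable C–H bond alpha to oxygen, and 2 is in excess with slow addition of 10 to suppress azine formation.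

Step 8
Reactants: 12 5'-bromo-7-(tert-butyldimethylsilyloxy)-4'-methoxy-2'-(triisopropylsilyloxy)isoflavone; 13 tributyl(3-methylbut-2-enyl)stannane
Product: 14 7-(tert-butyldimethylsilyloxy)-4'-methoxy-5'-(3-methylbut-2-enyl)-2'-(triisopropylsilyloxy)isoflavone
Conditions: Pd(PPh3)4 (5 mol%), toluene, 100 °C
Reagents that add atoms: none
Why: Stille coupling: oxidative addition of zerovalent palladium into the C5'–Br bond, transmetalation of the allylic stannane and reductive elimination, which with triphenylphosphine ligands normally joins the less substituted terminus and so gives the prenyl and not the 1,1-dimethylallyl arene; no base or fluoride is present, so both silyl ethers should survive.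

Step 9
Reactants: 14 7-(tert-butyldimethylsilyloxy)-4'-methoxy-5'-(3-methylbut-2-enyl)-2'-(triisopropylsilyloxy)isoflavone
Product: 16 (3S,4S)-7-(tert-butyldimethylsilyloxy)-3-[4-methoxy-5-(3-methylbut-2-enyl)-2-(triisopropylsilyloxy)phenyl]chroman-4-ol, via racemic isoflavanone 15 (not isolated)
Conditions: RuCl(p-cymene)[(S,S)-TsDPEN] (3 mol%), HCO2H, Et3N, EtOAc, 40 °C
Reagents that add atoms: none
Why: Noyori–Ikariya asymmetric transfer hydrogenation with dynamic kinetic resolution, a sequence known for isoflavones: the ruthenium hydride first reduces C2=C3 in conjugate fashion to 15, whose C3 epimerises through the enol in the amine buffer. The catalyst then reduces only the (3S) ketone, from the face anti to ring B, so C4 is set as (S) by the catalyst (arene-side preference as in 4-chromanone) and C3 as (S) by the cis relationship; the isolated prenyl alkene is not touched by this hydride.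

Step 10
Reactants: 16 (3S,4S)-7-(tert-butyldimethylsilyloxy)-3-[4-methoxy-5-(3-methylbut-2-enyl)-2-(triisopropylsilyloxy)phenyl]chroman-4-ol
Product: 17 (3S)-7-(tert-butyldimethylsilyloxy)-4'-methoxy-5'-(3-methylbut-2-enyl)-2'-(triisopropylsilyloxy)isoflavanone
Conditions: Dess–Martin periodinane, NaHCO3, CH2Cl2, 0 °C to rt
Reagents that add atoms: none
Why: Dess–Martin oxidation of the secondary benzylic carbinol by ligand exchange at iodine and loss of the C4 hydrogen; the bicarbonate buffer prevents acid-induced ionisation at C4, and C3, the alkene and the silyl ethers are not involved, so the configuration at C3 should be carried over.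

Step 11
Reactants: 17 (3S)-7-(tert-butyldimethylsilyloxy)-4'-methoxy-5'-(3-methylbut-2-enyl)-2'-(triisopropylsilyloxy)isoflavanone
Product: 18 (3S)-7-hydroxy-3-[2-hydroxy-4-methoxy-5-(3-methylbut-2-enyl)phenyl]chroman-4-one
Conditions: Bu4NF, AcOH (1.2 equiv per fluoride), THF, 0 °C
Reagents that add atoms: none
Why: Fluoride-induced cleavage of the two aryl silyl ethers, which is fast because phenoxides are good leaving groups from silicon; acetic acid protonates each phenoxide as it forms, so the medium should stay too weakly basic to remove the C3 hydrogen, and the prenyl group is inert.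

## Compound list

1 | 6-hydroxybenzofuran-3(2H)-one | O=C1COc2cc(O)ccc12 | starting material
2 | 3,6-bis(tert-butyldimethylsilyloxy)benzofuran | CC(C)(C)[Si](C)(C)Oc1ccc2c(O[Si](C)(C)C(C)(C)C)coc2c1 | intermediate
3 | 2-hydroxy-4-methoxybenzaldehyde | COc1ccc(C=O)c(O)c1 | starting material
4 | 5-bromo-2-hydroxy-4-methoxybenzaldehyde | COc1cc(O)c(C=O)cc1Br | intermediate
5 | 5-bromo-4-methoxy-2-(triisopropylsilyloxy)benzaldehyde | COc1cc(O[Si](C(C)C)(C(C)C)C(C)C)c(C=O)cc1Br | intermediate
6 | (E)-5-bromo-4-methoxy-2-(triisopropylsilyloxy)benzaldehyde oxime, formed in the flask and not isolated | COc1cc(O[Si](C(C)C)(C(C)C)C(C)C)c(/C=N/O)cc1Br | intermediate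
7 | 5-bromo-4-methoxy-2-(triisopropylsilyloxy)benzonitrile | COc1cc(O[Si](C(C)C)(C(C)C)C(C)C)c(C#N)cc1Br | intermediate
8 | lithium N,N'-bis(trimethylsilyl)-5-bromo-4-methoxy-2-(triisopropylsilyloxy)benzamidinate, formed in the flask and not isolated | COc1cc(O[Si](C(C)C)(C(C)C)C(C)C)c(C(=N[Si](C)(C)C)[N-][Si](C)(C)C)cc1Br.[Li+] | intermediate
9 | 5-bromo-4-methoxy-2-(triisopropylsilyloxy)benzamidinium chloride | COc1cc(O[Si](C(C)C)(C(C)C)C(C)C)c(C(N)=[NH2+])cc1Br.[Cl-] | intermediate
10 | 3-[5-bromo-4-methoxy-2-(triisopropylsilyloxy)phenyl]-3-chloro-3H-diazirine | COc1cc(O[Si](C(C)C)(C(C)C)C(C)C)c(C2(Cl)N=N2)cc1Br | intermediate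
11 | 1-[5-bromo-4-methoxy-2-(triisopropylsilyloxy)phenyl]-4,6b-bis(tert-butyldimethylsilyloxy)-1-chloro-1a,6b-dihydro-1H-cyclopropa[b][1]benzofuran, racemic, both C1 epimers, formed in the flask and not isolated | CC(C)(C)[Si](C)(C)Oc1ccc2c(c1)OC1C(Cl)(c3cc(Br)c(OC)cc3O[Si](C(C)C)(C(C)C)C(C)C)C21O[Si](C)(C)C(C)(C)C | intermediate
12 | 5'-bromo-7-(tert-butyldimethylsilyloxy)-4'-methoxy-2'-(triisopropylsilyloxy)isoflavone | CC(C)(C)[Si](C)(C)Oc1ccc2c(c1)occ(-c1cc(Br)c(OC)cc1O[Si](C(C)C)(C(C)C)C(C)C)c2=O | intermediate
13 | tributyl(3-methylbut-2-enyl)stannane | CCCC[Sn](CCCC)(CCCC)CC=C(C)C | starting material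
14 | 7-(tert-butyldimethylsilyloxy)-4'-methoxy-5'-(3-methylbut-2-enyl)-2'-(triisopropylsilyloxy)isoflavone | CC(C)(C)[Si](C)(C)Oc1ccc2c(c1)occ(-c1cc(CC=C(C)C)c(OC)cc1O[Si](C(C)C)(C(C)C)C(C)C)c2=O | intermediate
15 | racemic 7-(tert-butyldimethylsilyloxy)-4'-methoxy-5'-(3-methylbut-2-enyl)-2'-(triisopropylsilyloxy)isoflavanone, formed in the flask and not isolated | COc1cc(O[Si](C(C)C)(C(C)C)C(C)C)c(C2COc3cc(O[Si](C)(C)C(C)(C)C)ccc3C2=O)cc1CC=C(C)C | intermediate
16 | (3S,4S)-7-(tert-butyldimethylsilyloxy)-3-[4-methoxy-5-(3-methylbut-2-enyl)-2-(triisopropylsilyloxy)phenyl]chroman-4-ol (cis) | COc1cc(O[Si](C(C)C)(C(C)C)C(C)C)c([C@H]2COc3cc(O[Si](C)(C)C(C)(C)C)ccc3[C@H]2O)cc1CC=C(C)C | intermediate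
17 | (3S)-7-(tert-butyldimethylsilyloxy)-4'-methoxy-5'-(3-methylbut-2-enyl)-2'-(triisopropylsilyloxy)isoflavanone | COc1cc(O[Si](C(C)C)(C(C)C)C(C)C)c([C@H]2COc3cc(O[Si](C)(C)C(C)(C)C)ccc3C2=O)cc1CC=C(C)C | intermediate
18 | (3S)-7-hydroxy-3-[2-hydroxy-4-methoxy-5-(3-methylbut-2-enyl)phenyl]chroman-4-one | COc1cc(O)c([C@H]2COc3cc(O)ccc3C2=O)cc1CC=C(C)C | target

## Step count and least certain steps

Total: 11 steps. Longest linear sequence: 10 steps (3 to 18, steps 2 to 11); step 1 is a one-step branch.

**Step 7 (key step).**
- What may go wrong: the carbene may be lost to azine formation with unreacted diazirine, or to insertion into the neighbouring silyl group, before it reaches 2, because the donor-substituted aryl group makes it less electrophilic. The exo-chloro epimer of 11 may also ionise too slowly, so that the sequence stalls at the cyclopropane.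
- Fallback (known chemistry, carbon and aryl group introduced separately): setting out from 2, dibromocarbene (CHBr3, KOt-Bu, pentane, −20 °C to rt) is added to the enol double bond. The dibromocyclopropane opens with loss of bromide and silyl to 3-bromo-7-(tert-butyldimethylsilyloxy)chromen-4-one F1; this is the established ring expansion of cyclic silyl enol ethers to 2-haloenones. Ring B comes from purchased 2-bromo-5-methoxyphenol F2, which is silylated (TIPSCl, imidazole, DMF) to (2-bromo-5-methoxyphenoxy)triisopropylsilane F3 and borylated (B2pin2, PdCl2(dppf), KOAc, dioxane, 80 °C) to triisopropyl[5-methoxy-2-(4,4,5,5-tetramethyl-1,3,2-dioxaborolan-2-yl)phenoxy]silane F4. Suzuki–Miyaura coupling of F1 with F4 (Pd(OAc)2, SPhos, K3PO4, dioxane, 80 °C) gives 7-(tert-butyldimethylsilyloxy)-4'-methoxy-2'-(triisopropylsilyloxy)isoflavone F5. Bromination with N-bromosuccinimide (MeCN, 0 °C), directed para to the 2'-silyloxy and ortho to the 4'-methoxy group, returns to the route at 12.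

**Step 6 (Graham oxidation).**
- What may go wrong: cleavage of the aryl silyl ether or chlorination of the ring in alkaline hypochlorite, or decomposition of the diazirine on handling, because the electron-rich aryl group favours ionisation of the C–Cl bond.
- Fallback (the same carbene by α-elimination): from 5, deoxygenative chlorination ((COCl)2, catalytic Ph3PO, CH2Cl2) gives 1-bromo-5-(dichloromethyl)-2-methoxy-4-(triisopropylsilyloxy)benzene F6. F6 is deprotonated with KOt-Bu in the presence of 2 (hexane/THF, −20 °C to rt); the arylchlorocarbene adds to 2, adduct 11 opens as in step 7, and the route is rejoined at 12, so that 6 to 10 are bypassed.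

**Step 9 (transfer hydrogenation with dynamic kinetic resolution).**
- What may go wrong: hydride transfer to the crowded isoflavone may be slow, or the cis and facial preferences may erode, because the bulky 2'-silyloxy group sits beside C3. Loss of the ring A silyl ether would also open a quinone methide pathway from the carbinol.
- Fallback (C3 set by enantioselective protonation, not by reduction at C4): from 14, conjugate reduction with LiBH(s-Bu)3 (THF, −78 °C) and trapping of the enolate with Me3SiCl gives 7-(tert-butyldimethylsilyloxy)-3-[4-methoxy-5-(3-methylbut-2-enyl)-2-(triisopropylsilyloxy)phenyl]-4-(trimethylsilyloxy)-2H-chromene F7. Protonation of this silyl enol ether with phenol, catalysed by a chiral BINOL-derived N-triflyl thiophosphoramide (toluene, low temperature, catalyst enantiomer chosen on 2-aryl ketone models), gives 17 directly and replaces steps 9 and 10.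

**Step 8 (Stille prenylation).**
- What may go wrong: coupling through the γ-carbon of the prenyl unit to the 1,1-dimethylallyl isomer, or slow oxidative addition of zerovalent palladium into the electron-rich, ortho-methoxylated bromide, with protodebromination as the result.
- Fallback (allylation, then metathesis): from 12, Stille coupling with allyltributylstannane (Pd(PPh3)4, toluene, 100 °C), which has no regiochemical ambiguity, gives 5'-allyl-7-(tert-butyldimethylsilyloxy)-4'-methoxy-2'-(triisopropylsilyloxy)isoflavone F8. Cross-metathesis with 2-methylbut-2-ene (second-generation Grubbs catalyst RuCl2(=CHPh)(PCy3)(H2IMes), CH2Cl2, 40 °C) converts the allyl into the prenyl group and returns at 14.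

**Step 11 (desilylation).**
- What may go wrong: partial racemisation at C3 by enolisation, if fluoride or a liberated phenoxide acts as a base before acetic acid intercepts it.
- Fallback (silyl groups removed where C3 carries no acidic hydrogen): from 16, Bu4NF in THF gives (3S,4S)-3-[2-hydroxy-4-methoxy-5-(3-methylbut-2-enyl)phenyl]chromane-4,7-diol F9, which is kept free of acid to prevent pterocarpan closure. Activated MnO2 (acetone, rt) oxidises the para-hydroxylated benzylic carbinol under neutral conditions and gives 18 directly.

## Further compounds

F1 | step 7 | 3-bromo-7-(tert-butyldimethylsilyloxy)chromen-4-one | CC(C)(C)[Si](C)(C)Oc1ccc2c(c1)occ(Br)c2=O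
F2 | step 7 | 2-bromo-5-methoxyphenol (purchased) | COc1ccc(Br)c(O)c1
F3 | step 7 | (2-bromo-5-methoxyphenoxy)triisopropylsilane | COc1ccc(Br)c(O[Si](C(C)C)(C(C)C)C(C)C)c1
F4 | step 7 | triisopropyl[5-methoxy-2-(4,4,5,5-tetramethyl-1,3,2-dioxaborolan-2-yl)phenoxy]silane | COc1ccc(B2OC(C)(C)C(C)(C)O2)c(O[Si](C(C)C)(C(C)C)C(C)C)c1
F5 | step 7 | 7-(tert-butyldimethylsilyloxy)-4'-methoxy-2'-(triisopropylsilyloxy)isoflavone | CC(C)(C)[Si](C)(C)Oc1ccc2c(c1)occ(-c1ccc(OC)cc1O[Si](C(C)C)(C(C)C)C(C)C)c2=O
F6 | step 6 | 1-bromo-5-(dichloromethyl)-2-methoxy-4-(triisopropylsilyloxy)benzene | COc1cc(O[Si](C(C)C)(C(C)C)C(C)C)c(C(Cl)Cl)cc1Br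
F7 | step 9 | 7-(tert-butyldimethylsilyloxy)-3-[4-methoxy-5-(3-methylbut-2-enyl)-2-(triisopropylsilyloxy)phenyl]-4-(trimethylsilyloxy)-2H-chromene | COc1cc(O[Si](C(C)C)(C(C)C)C(C)C)c(C2=C(O[Si](C)(C)C)c3ccc(O[Si](C)(C)C(C)(C)C)cc3OC2)cc1CC=C(C)C
F8 | step 8 | 5'-allyl-7-(tert-butyldimethylsilyloxy)-4'-methoxy-2'-(triisopropylsilyloxy)isoflavone | CC(C)(C)[Si](C)(C)Oc1ccc2c(c1)occ(-c1cc(CC=C)c(OC)cc1O[Si](C(C)C)(C(C)C)C(C)C)c2=O
F9 | step 11 | (3S,4S)-3-[2-hydroxy-4-methoxy-5-(3-methylbut-2-enyl)phenyl]chromane-4,7-diol | COc1cc(O)c([C@H]2COc3cc(O)ccc3[C@H]2O)cc1CC=C(C)C
A1 | alternative 1 | 7-(methoxymethoxy)-2,2-dimethyl-4H-1,3-benzodioxin-4-one | COCOc1ccc2c(c1)OC(C)(C)OC2=O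
A2 | alternative 1 | (E)-1-methoxy-5-(2-methoxyethenyl)-4-(methoxymethoxy)-2-(3-methylbut-2-enyl)benzene | CO/C=C/c1cc(CC=C(C)C)c(OC)cc1OCOC
A3 | alternative 1 | 3-(methoxymethoxy)-6-(oxomethylidene)cyclohexa-2,4-dien-1-one | COCOC1=CC(=O)C(=C=O)C=C1
A4 | alternative 1 | 2,4'-dimethoxy-7,2'-bis(methoxymethoxy)-5'-(3-methylbut-2-enyl)isoflavanone, racemic diastereomer mixture | COC1Oc2cc(OCOC)ccc2C(=O)C1c1cc(CC=C(C)C)c(OC)cc1OCOC
A5 | alternative 1 | 4'-methoxy-7,2'-bis(methoxymethoxy)-5'-(3-methylbut-2-enyl)isoflavone | COCOc1ccc2c(c1)occ(-c1cc(CC=C(C)C)c(OC)cc1OCOC)c2=O
A6 | alternative 2 | (E)-1-methoxy-2-[4-methoxy-2-(methoxymethoxy)-5-(3-methylbut-2-enyl)phenyl]pent-1-en-4-yn-3-one | CO/C=C(/C(=O)C#C)c1cc(CC=C(C)C)c(OC)cc1OCOC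
A7 | alternative 2 | 1-methoxy-1,3-bis(trimethylsiloxy)buta-1,3-diene | COC(O[Si](C)(C)C)=CC(=C)O[Si](C)(C)C
A8 | alternative 2 | (E)-1-(2,4-dihydroxyphenyl)-3-methoxy-2-[4-methoxy-2-(methoxymethoxy)-5-(3-methylbut-2-enyl)phenyl]prop-2-en-1-one | CO/C=C(/C(=O)c1ccc(O)cc1O)c1cc(CC=C(C)C)c(OC)cc1OCOC
A9 | alternative 2 | 7-hydroxy-4'-methoxy-2'-(methoxymethoxy)-5'-(3-methylbut-2-enyl)isoflavone | COCOc1cc(OC)c(CC=C(C)C)cc1-c1coc2cc(O)ccc2c1=O
A10 | alternative 3 | (S)-2-[4-methoxy-5-(3-methylbut-2-enyl)-2-(triisopropylsilyloxy)phenyl]-3-[3-(triisopropylsilyloxy)phenoxy]propanoic acid | COc1cc(O[Si](C(C)C)(C(C)C)C(C)C)c([C@@H](COc2cccc(O[Si](C(C)C)(C(C)C)C(C)C)c2)C(=O)O)cc1CC=C(C)C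
A11 | alternative 3 | (S)-4'-methoxy-5'-(3-methylbut-2-enyl)-7,2'-bis(triisopropylsilyloxy)isoflavanone | COc1cc(O[Si](C(C)C)(C(C)C)C(C)C)c([C@H]2COc3cc(O[Si](C(C)C)(C(C)C)C(C)C)ccc3C2=O)cc1CC=C(C)C
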